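- In a one-step world, substrate turns into product at a pseudo-first-order rate under a steady catalyst, so the percent curve ignores the substrate charge.

all flasks: free catalyst 2.5 mM; second catalyst 7.5 mM
- cedar: substrate 0.050 M; coupling partner 0.075 M; run made earlier
- oak: substrate 0.070 M; coupling partner 0.075 M; run made earlier
- maple: substrate 0.11 M; coupling partner 0.075 M; run made earlier
- grey: substrate 0.050 M; coupling partner 0.0750 M; everything together at the start; time 50 min
- violet: substrate 0.050 M; coupling partner 0.0750 M (fed, over 40 min); all else is in the flask from the start; the feed brings no volume worth counting; time 50 min
- teal: substrate 0.050 M (fed, over 40 min); coupling partner 0.0750 M; all else is in the flask from the start; the feed brings no volume worth counting; time 50 min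
- ochre: substrate 0.050 M; coupling partner 0.0750 M (fed, over 10 min); all else is in the flask from the start; the feed brings no volume worth counting; time 50 min
- green: substrate 0.050 M; coupling partner 0.0750 M (in portions, 3, over 40 min); first portion at the start, last at 40 min; time 50 min

| run | time / min | product / % |
|---|---|---|
| cedar | 8.00 | 20 |
| cedar | 15.0 | 38 |
| cedar | 25.0 | 60 |
| cedar | 30.0 | 64 |
| oak | 3.00 | 4 |
| oak | 8.00 | 17 |
| oak | 15.0 | 38 |
| oak | 40.0 | 68 |
| maple | 10.0 | 23 |
| maple | 20.0 | 41 |
| maple | 30.0 | 55 |
| maple | 40.0 | 59 |

(readings scatter by 2 percentage points)



* which flask leads in amount of product, in percent of the substrate charged ("all alike" within 1.5 percentage points) (grey / violet / teal / ochre / green / all alike)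
* how much product is there at the end, in percent of the substrate charged: grey
* how much product is there at the end, in percent of the substrate charged: violet
* how much product is there at the end, in percent of the substrate charged: teal
* how much product is there at the end, in percent of the substrate charged: ochre
* how much product is there at the end, in percent of the substrate charged: green

- Cedar and oak, with 0.050 M and 0.070 M of substrate, both read 38% at 15.0 min, which fits that picture.
- Exposure x is the natural logarithm of the inverse of the fraction not yet product, and its rate k is x per minute. Cedar's reading at 15.0 min gives k = 0.0319 min⁻¹.
- The bench rule treats a fed charge as a batch arriving at its mean time, 20.0 min. For teal, this first round gives 61.6%.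
- The rule needs a steady k. From cedar at 25.0 min to oak at 40.0 min, x climbs at 0.0149 min⁻¹, slower than before. The ratio of these two rates, read from scattered readings, is 0.467, so the exposure clock appears to fade, and teal's substrate arrives late on that clock.
- The second round puts this curve back in, taking teal's catalyst to age as cedar's does. Extending oak's reading at the late rate gives x = 1.29 at 50 min, so this reckoning puts grey, charged as cedar, at 72.4% of product.
- At teal's mean arrival, the mean of cedar's two neighbouring readings gives x = 0.697.
- The clock left, the exposure between a charge's mean arrival and the reading, is 0.591 for teal. This reckoning therefore puts teal near 44.6% of product.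
- The forecast put grey first, with 65% for grey, 55% for violet, 30% for teal, 64% for ochre and 61% for green, holding that “the catalyst's life runs on a clock”; this reckoning stands higher for grey and teal.
- The flasks give grey 79.8%, violet 79.8%, teal 36.5%, ochre 84.0% and green 76.3%, so ochre leads.

    substrate + free catalyst → free catalyst + intermediate (k = 49.0 L mol⁻¹ min⁻¹)
    coupling partner + second catalyst + intermediate → second catalyst + product (k = 190 L² mol⁻² min⁻¹)
    coupling partner + free catalyst → spent catalyst (k = 0.820 L mol⁻¹ min⁻¹)

- Teal's clock left reckoned 44.6% of product, and teal holds 36.5% as product and 8.73% as intermediate at 50.0 min. Teal's clock fades because coupling partner turns free catalyst into spent catalyst: with that passing struck out, teal gives 69.2% of product instead of 36.5%. For a neighbour of teal with 0.010 M of free catalyst, the clock left scaled by 4.00 is 2.36, which reckons 90.6% of product. That neighbour holds 23.1% as intermediate and 63.5% as product.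

The earlier runs and the new flask stem from a simulated flask with made-up constants; noise was put on by code.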